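**Assumptions:** the stereocentre in the SMILES is (2S), the natural flavanone series. The telescoped borylation/oxidation in step 2 is counted as one step. The purchased carbon sources are resorcinol, paraformaldehyde, prenyl chloride and ethoxyacetylene.

## Retrosynthetic overview

1. Target 16 ⇐ one acidic global deprotection (MOM and TBS) of flavanone 15.
2. 15 ⇐ C2–C1′ bond and the only stereocentre, by Pd(II)/pyridine-oxazoline asymmetric conjugate arylation of chromone 11 with arylboronic acid 14.
3. 11 ⇐ pyranone ring, by Rh-catalysed aldehyde C–H hydroacylation/annulation of salicylaldehyde 9 with ethoxyacetylene.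
4. 9 ⇐ double Suzuki prenylation of diiodide 6 with prenyl-Bpin 8; 6 ⇐ resorcinol by MOM protection, Ir C–H borylation/oxidation, ortho-formylation and iodination.
5. 14 ⇐ resorcinol by TBS protection, Ir meta-C–H borylation and boronate cleavage. Both benzene rings are bought; the pyranone ring is built in step 7 and becomes the chromanone in step 11.

## Route

**Step 1**
Reactants: 1 resorcinol
Product: 2 1,3-bis(methoxymethoxy)benzene
Conditions: NaH, MOMCl, DMF, 0 °C → rt
Reagents that add atoms: chloromethyl methyl ether, COCCl
Why: Williamson-type acetal protection of both phenols; MOM is small and survives the basic, organometallic and oxidative steps that follow.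

**Step 2**
Reactants: 2
Product: 3 3,5-bis(methoxymethoxy)phenol
Conditions: [Ir(OMe)(cod)]2 (1.5 mol%), dtbpy (3 mol%), B2pin2, THF, 80 °C; then aq NaOH, 30% H2O2, 0 °C → rt (one pot)
Reagents that add atoms: hydrogen peroxide, OO (B2pin2 is consumed; its boron is not retained)
Why: Sterically controlled Ir-catalysed aromatic C–H borylation goes to C5, the only C–H without an ortho substituent, and basic peroxide oxidation of the aryl boronate gives the phenol without touching the MOM ethers.

**Step 3**
Reactants: 3; 4 paraformaldehyde
Product: 5 2-hydroxy-4,6-bis(methoxymethoxy)benzaldehyde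
Conditions: MgCl2, Et3N, (CH2O)n, MeCN, reflux
Reagents that add atoms: none
Why: Magnesium-phenoxide-directed ortho-formylation (Casiraghi/Skattebøl type) is ortho-specific, and the two ortho positions of 3 are equivalent, so one aldehyde results.

**Step 4**
Reactants: 5
Product: 6 2-hydroxy-3,5-diiodo-4,6-bis(methoxymethoxy)benzaldehyde
Conditions: BnMe3N·ICl2 (2.2 equiv), NaHCO3, CH2Cl2/MeOH, rt
Reagents that add atoms: benzyltrimethylammonium dichloroiodate, C[N+](C)(C)Cc1ccccc1.Cl[I-]Cl
Why: Electrophilic aromatic iodination under buffered conditions; the two remaining ring C–H positions (ortho and para to the free OH, each flanked by oxygens) are both wanted, so exhaustive iodination has no regiochemical issue.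

**Step 5**
Reactants: 7 1-chloro-3-methylbut-2-ene (prenyl chloride)
Product: 8 4,4,5,5-tetramethyl-2-(3-methylbut-2-en-1-yl)-1,3,2-dioxaborolane (prenyl-Bpin)
Conditions: Mg, THF, 0 °C; then i-PrOBpin, −78 °C → rt
Reagents that add atoms: 2-isopropoxy-4,4,5,5-tetramethyl-1,3,2-dioxaborolane, CC(C)OB1OC(C)(C)C(C)(C)O1
Why: Grignard formation and borylation with a borate ester gives the primary (linear) allylic boronate.

**Step 6**
Reactants: 6; 8 (3 equiv)
Product: 9 2-hydroxy-4,6-bis(methoxymethoxy)-3,5-bis(3-methylbut-2-en-1-yl)benzaldehyde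
Conditions: Pd-PEPPSI-IPent (5 mol%), 5 M aq KOH, THF, 65 °C
Reagents that add atoms: none
Why: Double Suzuki–Miyaura sp2–sp3 coupling; the bulky NHC–Pd catalyst handles di-ortho-substituted aryl iodides and lets the allyl-Pd equilibrate (σ–π–σ) to the primary terminus before reductive elimination, giving linear prenyl groups, while the aldehyde is deactivated as its chelated phenoxide.

**Step 7**
Reactants: 9; 10 ethoxyacetylene (3 equiv, hexanes solution)
Product: 11 5,7-bis(methoxymethoxy)-6,8-bis(3-methylbut-2-en-1-yl)-4H-chromen-4-one
Conditions: [Rh(cod)Cl]2 (2.5 mol%), dppf (6 mol%), K3PO4 (0.5 equiv), toluene, 70 °C, sealed tube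
Reagents that add atoms: none
Why: Proposed new method: phenoxide-chelated Rh(I) inserts into the aldehyde C–H bond to give an acyl–Rh(III)–H, which adds across the ynol ether with Rh at the unhindered terminal carbon and H at the electrophilic O-bearing carbon; C–C reductive elimination gives ArC(O)CH=CH–OEt, and the ortho-phenoxide then closes 6-endo by oxa-Michael addition and expels ethoxide to give the 2,3-unsubstituted chromone, redox-neutral. The closest known reaction type is Rh/diphosphine-catalysed chelation-assisted hydroacylation of alkynes with salicylaldehydes (including its hydroacylation/oxa-Michael variant to chromanones); an ynol ether as an acetylene equivalent with a built-in leaving group has not been shown.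

**Step 8**
Reactants: 1 resorcinol
Product: 12 1,3-bis(tert-butyldimethylsilyloxy)benzene
Conditions: TBSCl, imidazole, DMF, rt
Reagents that add atoms: tert-butyldimethylsilyl chloride, CC(C)(C)[Si](C)(C)Cl
Why: Standard silylation; the bulky silyl ethers reinforce the steric bias in the next step, give a lipophilic boronic acid, and cleave under the same acid conditions as MOM at the end.

**Step 9**
Reactants: 12
Product: 13 2-[3,5-bis(tert-butyldimethylsilyloxy)phenyl]-4,4,5,5-tetramethyl-1,3,2-dioxaborolane
Conditions: [Ir(OMe)(cod)]2 (1.5 mol%), dtbpy (3 mol%), B2pin2, hexane, 80 °C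
Reagents that add atoms: bis(pinacolato)diboron, CC1(C)OB(B2OC(C)(C)C(C)(C)O2)OC1(C)C
Why: Ir-catalysed C–H borylation of a 1,3-disubstituted arene occurs only at C5, meta to both silyloxy groups.

**Step 10**
Reactants: 13
Product: 14 [3,5-bis(tert-butyldimethylsilyloxy)phenyl]boronic acid
Conditions: NaIO4, NH4OAc, acetone/H2O, rt
Reagents that add atoms: water, O
Why: Oxidative cleavage of the pinacol diol under near-neutral conditions frees the boronic acid needed for transmetalation, without loss of the aryl silyl ethers.

**Step 11**
Reactants: 11; 14 (2.5 equiv)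
Product: 15 (2S)-2-[3,5-bis(tert-butyldimethylsilyloxy)phenyl]-5,7-bis(methoxymethoxy)-6,8-bis(3-methylbut-2-en-1-yl)-2,3-dihydro-4H-chromen-4-one
Conditions: Pd(OCOCF3)2 (10 mol%), (R)-t-BuPyOx (12 mol%), NH4PF6 (30 mol%), H2O (5 equiv), ClCH2CH2Cl, 60 °C, Ar
Reagents that add atoms: none
Why: Cationic Pd(II)/pyridine-oxazoline asymmetric conjugate addition of an arylboronic acid to a chromone; the ligand directs aryl transfer to the Re face of C2 to give (2S). The (R)-ligand is chosen by analogy with the sense this catalyst class shows for cyclic enones; if a model chromone shows the opposite sense, the (S)-ligand is used. Base-free conditions avoid retro-oxa-Michael racemisation, and the trisubstituted prenyl alkenes do not insert.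

**Step 12**
Reactants: 15
Product: 16 (2S)-2-(3,5-dihydroxyphenyl)-5,7-dihydroxy-6,8-bis(3-methylbut-2-en-1-yl)-2,3-dihydro-4H-chromen-4-one (target)
Conditions: 3 M aq HCl, MeOH/THF, 45 °C
Reagents that add atoms: none
Why: Acid-catalysed methanolysis removes both MOM acetals and both aryl silyl ethers in one operation; no base is present, so C2 is not epimerised, and the mild temperature limits prenyl/phenol cyclisation to chromans.

## Compound list

1 | resorcinol | Oc1cccc(O)c1 | starting material
2 | 1,3-bis(methoxymethoxy)benzene | COCOc1cccc(OCOC)c1 | intermediate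
3 | 3,5-bis(methoxymethoxy)phenol | COCOc1cc(O)cc(OCOC)c1 | intermediate
4 | paraformaldehyde (formaldehyde unit) | C=O | starting material
5 | 2-hydroxy-4,6-bis(methoxymethoxy)benzaldehyde | O=Cc1c(O)cc(OCOC)cc1OCOC | intermediate
6 | 2-hydroxy-3,5-diiodo-4,6-bis(methoxymethoxy)benzaldehyde | O=Cc1c(O)c(I)c(OCOC)c(I)c1OCOC | intermediate
7 | 1-chloro-3-methylbut-2-ene | CC(C)=CCCl | starting material
8 | 4,4,5,5-tetramethyl-2-(3-methylbut-2-en-1-yl)-1,3,2-dioxaborolane | CC(C)=CCB1OC(C)(C)C(C)(C)O1 | intermediate
9 | 2-hydroxy-4,6-bis(methoxymethoxy)-3,5-bis(3-methylbut-2-en-1-yl)benzaldehyde | O=Cc1c(O)c(CC=C(C)C)c(OCOC)c(CC=C(C)C)c1OCOC | intermediate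
10 | ethoxyacetylene | C#COCC | starting material
11 | 5,7-bis(methoxymethoxy)-6,8-bis(3-methylbut-2-en-1-yl)-4H-chromen-4-one | O=c1ccoc2c(CC=C(C)C)c(OCOC)c(CC=C(C)C)c(OCOC)c12 | intermediate
12 | 1,3-bis(tert-butyldimethylsilyloxy)benzene | CC(C)(C)[Si](C)(C)Oc1cccc(O[Si](C)(C)C(C)(C)C)c1 | intermediate
13 | 2-[3,5-bis(tert-butyldimethylsilyloxy)phenyl]-4,4,5,5-tetramethyl-1,3,2-dioxaborolane | CC(C)(C)[Si](C)(C)Oc1cc(B2OC(C)(C)C(C)(C)O2)cc(O[Si](C)(C)C(C)(C)C)c1 | intermediate
14 | [3,5-bis(tert-butyldimethylsilyloxy)phenyl]boronic acid | CC(C)(C)[Si](C)(C)Oc1cc(B(O)O)cc(O[Si](C)(C)C(C)(C)C)c1 | intermediate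
15 | (2S)-2-[3,5-bis(tert-butyldimethylsilyloxy)phenyl]-5,7-bis(methoxymethoxy)-6,8-bis(3-methylbut-2-en-1-yl)chroman-4-one | CC(C)=CCc1c(OCOC)c(CC=C(C)C)c2c(c1OCOC)C(=O)C[C@@H](c1cc(O[Si](C)(C)C(C)(C)C)cc(O[Si](C)(C)C(C)(C)C)c1)O2 | intermediate
16 | (2S)-2-(3,5-dihydroxyphenyl)-5,7-dihydroxy-6,8-bis(3-methylbut-2-en-1-yl)chroman-4-one | CC(C)=CCc1c(O)c(CC=C(C)C)c2c(c1O)C(=O)C[C@@H](c1cc(O)cc(O)c1)O2 | target

## Summary

**Total step count:** 12

**Longest linear sequence:** 8 (steps 1, 2, 3, 4, 6, 7, 11, 12). The aryl boronic acid branch (steps 8–10) and the prenyl boronate branch (step 5) lie off the main line.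

**Steps most likely to fail, with fallbacks**

1. **Step 7 (proposed new Rh hydroacylation/annulation).** Risks are ynol ether oligomerisation, phenol addition to the alkyne, or aldehyde decarbonylation. Fallback with known chemistry: add ethynylmagnesium bromide to aldehyde 9, oxidise the propargylic alcohol with MnO2 to the 2-hydroxyaryl ethynyl ketone, and close it 6-endo with Et2NH or K2CO3 to chromone 11.
2. **Step 11 (asymmetric conjugate arylation).** The chromone is electron-rich, 5-alkoxy-substituted and fully substituted on ring A, a substrate type not yet tested in this reaction, so conversion and ee are uncertain. Fallback: convert 9 to the methyl ketone (MeMgBr, then Dess–Martin oxidation), run a Claisen–Schmidt condensation with protected 3,5-dihydroxybenzaldehyde to the 2′-hydroxychalcone, cyclise by oxa-Michael addition (NaOAc for racemate, or a cinchona-thiourea catalyst), and separate enantiomers by chiral SFC if needed.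
3. **Step 6 (double prenyl Suzuki coupling).** Both iodides are di-ortho-substituted, and linear versus branched selectivity and protodeiodination are concerns. Fallback: drop cross-coupling for classical nucleophilic C-prenylation. Remove MOM from 5 to give 2,4,6-trihydroxybenzaldehyde, doubly C-prenylate with prenyl bromide and aqueous KOH (or DBU), then re-protect with MOMCl/i-Pr2NEt, which leaves the chelated 2-OH free, to reach 9.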